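Everything rests on the C2–C1′ bond between pyranone ring C and catechol ring B. C2 is bonded to O1, C3 and C1′, so it is a masked aroyl carbon and can come from carbon monoxide. A palladium-catalysed three-component carbonylative annulation of a protected 4-bromocatechol, CO and an o-hydroxyacetophenone forms C1′–C2, C2–C3 and O1–C2, that is all of ring C, in one operation. The acetophenone precursor already carries the C6 sulfate, installed by Elbs persulfate oxidation para to the phenol that becomes O1. As a base-stable anion it also masks O6. Hydrogenolysis of four benzyl ethers ends the route.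

Key step: step 3

Remark: the target has no stereocentre or stereogenic axis, so no stereocontrol is needed. It is drawn as the free hydrogen sulfate, so the potassium salt carried through the route is protonated only in the last operation, in the cold.

Step 1
Reactants: 1 2,4,6-trihydroxyacetophenone
Product: 2 1-[2,4-bis(benzyloxy)-6-hydroxyphenyl]ethanone
Conditions: BnBr (2.1 equiv), K2CO3 (2.2 equiv), DMF, 0 °C to rt
Reagents that add atoms: benzyl bromide BrCc1ccccc1
Why: Williamson etherification alkylates the 4-OH and one of the two equivalent ortho OH groups, while the remaining ortho OH stays hydrogen-bonded to the acetyl carbonyl and resists a third alkylation under mild base.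

Step 2
Reactants: 2 1-[2,4-bis(benzyloxy)-6-hydroxyphenyl]ethanone
Product: 3 potassium 3-acetyl-2,6-bis(benzyloxy)-4-hydroxyphenyl sulfate
Conditions: K2S2O8 (1.1 equiv, slow addition), aq. KOH, pyridine co-solvent, 10–20 °C; AcOH to pH 7; Et2O wash to recover 2; n-BuOH extraction of the salt
Reagents that add atoms: potassium peroxodisulfate [K+].[K+].[O-]S(=O)(=O)OOS(=O)(=O)[O-]
Why: In the Elbs persulfate oxidation the phenolate attacks a peroxide oxygen of peroxodisulfate through its only free para carbon, and the aryl sulfate that forms first is stable in base, so it is kept here by omitting the usual acid hydrolysis.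

Step 3
Reactants: 3 potassium 3-acetyl-2,6-bis(benzyloxy)-4-hydroxyphenyl sulfate; 4 4-bromo-1,2-bis(benzyloxy)benzene; 5 carbon monoxide
Product: 8 potassium 5,7-bis(benzyloxy)-2-[3,4-bis(benzyloxy)phenyl]-4-oxo-4H-chromen-6-yl sulfate, via aryl ester 6 (not isolated), via diketone 7 (not isolated)
Conditions: Pd(OAc)2 (2 mol%), dppb (4 mol%), DBU (3 equiv), CO (10 bar), dry DMF, 120 °C; work-up with aq. KHCO3/KCl to keep the potassium counter-ion
Reagents that add atoms: none
Why: Pd(0) inserts into the C–Br bond of 4, and migratory insertion of CO into the aryl–Pd bond creates the C1′–C2 bond as an aroyl-palladium species, which the DBU-generated phenoxide of 3 captures to give ester 6. DBU then enolises the acetyl group and a Baker–Venkataraman O-to-C acyl shift forms C2–C3 (diketone 7), after which the released phenoxide oxygen adds to the aroyl carbonyl and water is lost. The closest known reaction type is the palladium-catalysed carbonylative coupling of aryl bromides with 2-hydroxyacetophenones to flavones, applied here to a more substituted pair. The one ring closed, pyranone ring C, closes in a 6-exo-trig mode (O1 onto the C2 carbonyl) followed by dehydration, and no stereocentre is formed. The step needs capture of the aroyl-palladium by a single oxygen; this is secured because O5 and O7 are benzylated and O6 is a non-nucleophilic sulfate anion, so only the oxygen that becomes O1 is free and the 5,6,7-pattern cannot scramble to the 5,7,8-isomer. The sulfate monoester anion should tolerate DBU, Pd(0) and CO because it is cleaved only by acid and the medium stays basic throughout.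

Step 4
Reactants: 8 potassium 5,7-bis(benzyloxy)-2-[3,4-bis(benzyloxy)phenyl]-4-oxo-4H-chromen-6-yl sulfate
Product: 10 2-(3,4-dihydroxyphenyl)-5,7-dihydroxy-4-oxo-4H-chromen-6-yl hydrogen sulfate, via potassium salt 9 (not isolated)
Conditions: H2 (1 atm), 10% Pd/C, MeOH–THF, rt, argon-flushed work-up; filter; HCl (1.0 equiv, MeOH), 0 °C; cold C18 desalting; freeze-drying
Reagents that add atoms: none
Why: Catalytic hydrogenolysis cleaves the four benzyl aryl ethers under neutral conditions that leave the aryl sulfate salt and the conjugated C2–C3 double bond untouched, and one equivalent of cold acid then only protonates the sulfate.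

Compound list
1 | 2,4,6-trihydroxyacetophenone | CC(=O)c1c(O)cc(O)cc1O | starting material
2 | 1-[2,4-bis(benzyloxy)-6-hydroxyphenyl]ethanone | CC(=O)c1c(O)cc(OCc2ccccc2)cc1OCc1ccccc1 | intermediate
3 | potassium 3-acetyl-2,6-bis(benzyloxy)-4-hydroxyphenyl sulfate | CC(=O)c1c(O)cc(OCc2ccccc2)c(OS(=O)(=O)[O-])c1OCc1ccccc1.[K+] | intermediate
4 | 4-bromo-1,2-bis(benzyloxy)benzene | Brc1ccc(OCc2ccccc2)c(OCc2ccccc2)c1 | starting material
5 | carbon monoxide | [C-]#[O+] | starting material
6 | potassium 3-acetyl-2,6-bis(benzyloxy)-4-{[3,4-bis(benzyloxy)benzoyl]oxy}phenyl sulfate (aryl ester, not isolated) | CC(=O)c1c(OC(=O)c2ccc(OCc3ccccc3)c(OCc3ccccc3)c2)cc(OCc2ccccc2)c(OS(=O)(=O)[O-])c1OCc1ccccc1.[K+] | intermediate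
7 | potassium 2,6-bis(benzyloxy)-3-{3-[3,4-bis(benzyloxy)phenyl]-3-oxopropanoyl}-4-hydroxyphenyl sulfate (1,3-diketone, not isolated) | O=C(CC(=O)c1ccc(OCc2ccccc2)c(OCc2ccccc2)c1)c1c(O)cc(OCc2ccccc2)c(OS(=O)(=O)[O-])c1OCc1ccccc1.[K+] | intermediate
8 | potassium 5,7-bis(benzyloxy)-2-[3,4-bis(benzyloxy)phenyl]-4-oxo-4H-chromen-6-yl sulfate | O=c1cc(-c2ccc(OCc3ccccc3)c(OCc3ccccc3)c2)oc2cc(OCc3ccccc3)c(OS(=O)(=O)[O-])c(OCc3ccccc3)c12.[K+] | intermediate
9 | potassium 2-(3,4-dihydroxyphenyl)-5,7-dihydroxy-4-oxo-4H-chromen-6-yl sulfate (not isolated) | O=c1cc(-c2ccc(O)c(O)c2)oc2cc(O)c(OS(=O)(=O)[O-])c(O)c12.[K+] | intermediate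
10 | 2-(3,4-dihydroxyphenyl)-5,7-dihydroxy-4-oxo-4H-chromen-6-yl hydrogen sulfate | O=c1cc(-c2ccc(O)c(O)c2)oc2cc(O)c(OS(=O)(=O)O)c(O)c12 | target

Total step count: 4. Longest linear sequence: 4 (1 → 2 → 3 → 8 → 10).

Steps most likely to fail

Step 3.
- What may go wrong: oxidative addition of the electron-rich bromide may be slow under CO pressure. The cascade may stall at the ester or diketone stage. The sulfate may be lost thermally.
- Fallback (from 3, back at 8): ring C is closed first and the same C2–C1′ bond is made afterwards.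
  - Condensation of 3 with N,N-dimethylformamide dimethyl acetal (toluene, 90 °C) gives the enaminone F1.
  - Brief treatment with cold dilute aqueous HCl/CH2Cl2 closes it to the 2-unsubstituted chromone F2.
  - Pd(II)-catalysed conjugate addition of commercial 3,4-bis(benzyloxy)phenylboronic acid to C2 (Pd(TFA)2, 2,2′-bipyridine, aqueous MeOH, 60 °C) gives the racemic flavanone F3.
  - Aerobic palladium dehydrogenation (Pd(TFA)2, DMSO, O2, 80 °C) converts F3 into 8.

Step 2.
- What may go wrong: the lipophilic phenolate may convert poorly in the aqueous medium. Radical over-oxidation of the electron-rich ring may compete. The amphiphilic salt may be lost during isolation.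
- Fallback (from 2, back at 3): oxygenation and sulfation are separated.
  - Teuber oxidation of 2 with Fremy's salt (aqueous acetone, phosphate buffer) gives the p-quinone F4.
  - Sodium dithionite reduces it to the hydroquinone F5.
  - Sulfur trioxide–pyridine (1.1 equiv, pyridine, rt) sulfates only the non-chelated hydroxyl, because the other is hydrogen-bonded to the acetyl carbonyl. A KHCO3 work-up delivers 3.

Step 4.
- What may go wrong: debenzylation at the hindered O5 may be incomplete and give inseparable salt mixtures. The sulfate may be lost through acid solvolysis on the catalyst support or during release of the free acid.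
- Fallback (from 8, back at 10): the anionic sulfate is exchanged for a neutral protected sulfate diester that can be chromatographed.
  - Deliberate solvolysis of 8 (1 M HCl, THF, 50 °C) gives the 6-hydroxyflavone F6.
  - 2,2,2-Trichloroethyl chlorosulfate (Et3N, DMAP, THF) converts it into the trichloroethyl sulfate diester F7.
  - One buffered transfer hydrogenolysis (Pd/C, ammonium formate, MeOH) removes the trichloroethyl group and all four benzyl groups to give the ammonium salt F8.
  - One equivalent of cold HCl turns F8 into 10.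

Further compounds
F1 | step 3 | potassium 2,6-bis(benzyloxy)-3-[(E)-3-(dimethylamino)prop-2-enoyl]-4-hydroxyphenyl sulfate | CN(C)/C=C/C(=O)c1c(O)cc(OCc2ccccc2)c(OS(=O)(=O)[O-])c1OCc1ccccc1.[K+]
F2 | step 3 | potassium 5,7-bis(benzyloxy)-4-oxo-4H-chromen-6-yl sulfate | O=c1ccoc2cc(OCc3ccccc3)c(OS(=O)(=O)[O-])c(OCc3ccccc3)c12.[K+]
F3 | step 3 | potassium 5,7-bis(benzyloxy)-2-[3,4-bis(benzyloxy)phenyl]-4-oxochroman-6-yl sulfate (racemic) | O=C1CC(c2ccc(OCc3ccccc3)c(OCc3ccccc3)c2)Oc2cc(OCc3ccccc3)c(OS(=O)(=O)[O-])c(OCc3ccccc3)c21.[K+]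
F4 | step 2 | 2-acetyl-3,5-bis(benzyloxy)cyclohexa-2,5-diene-1,4-dione | CC(=O)C1=C(OCc2ccccc2)C(=O)C(OCc2ccccc2)=CC1=O
F5 | step 2 | 1-[2,4-bis(benzyloxy)-3,6-dihydroxyphenyl]ethanone | CC(=O)c1c(O)cc(OCc2ccccc2)c(O)c1OCc1ccccc1
F6 | step 4 | 5,7-bis(benzyloxy)-2-[3,4-bis(benzyloxy)phenyl]-6-hydroxy-4H-chromen-4-one | O=c1cc(-c2ccc(OCc3ccccc3)c(OCc3ccccc3)c2)oc2cc(OCc3ccccc3)c(O)c(OCc3ccccc3)c12
F7 | step 4 | 5,7-bis(benzyloxy)-2-[3,4-bis(benzyloxy)phenyl]-4-oxo-4H-chromen-6-yl 2,2,2-trichloroethyl sulfate | O=c1cc(-c2ccc(OCc3ccccc3)c(OCc3ccccc3)c2)oc2cc(OCc3ccccc3)c(OS(=O)(=O)OCC(Cl)(Cl)Cl)c(OCc3ccccc3)c12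
F8 | step 4 | ammonium 2-(3,4-dihydroxyphenyl)-5,7-dihydroxy-4-oxo-4H-chromen-6-yl sulfate | O=c1cc(-c2ccc(O)c(O)c2)oc2cc(O)c(OS(=O)(=O)[O-])c(O)c12.[NH4+]
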